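The numbers in the tables are calculated for an exercise; scatter was added.

Divide the gain in product by the gain in homo dimer over one stretch of a run, and time drops out. Five flasks share the same charges and differ in how these go in, so that quotient is the thing to follow.

| flask | substrate | reagent | remark | time |
|---|---|---|---|---|
| oak | 20 mM | 16 mM | run made earlier |  |
| larch | 20 mM | 8 mM | run made earlier |  |
| birch | 20 mM | 32 mM | run made earlier |  |
| cedar | 10 mM | 16 mM | run made earlier |  |
| dusk | 20 mM | 16.0 mM (fed, over 2.0 h) | all else is in the flask from the start; the feed brings no volume worth counting | 3.0 h |
| midnight | 20 mM (fed, over 2.0 h) | 16.0 mM | all else is in the flask from the start; the feed brings no volume worth counting | 3.0 h |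
| dawn | 20 mM (fed, over 12 min) | 16.0 mM | all else is in the flask from the start; the feed brings no volume worth counting | 3.0 h |
| spring | 20 mM (in portions, 5, over 2.0 h) | 16.0 mM | first portion at the start, last at 2.0 h | 3.0 h |
| autumn | 20 mM | 16.0 mM | everything together at the start | 3.0 h |

- oak (time / min: homo dimer / %, product / %, substrate / %): 8.00: 10, 11, 77; 20.0: 16, 27, 53; 50.0: 27, 46, 28; 120: 31, 59, 7
- larch (time / h: homo dimer / %, product / %, substrate / %): 0.250: 20, 13, 70; 0.667: 30, 20, 46; 1.50: 43, 31, 27; 4.00: 50, 36, 12
- birch (time / h: homo dimer / %, product / %, substrate / %): 0.417: 17, 55, 31; 1.33: 14, 85, 2; 2.50: 13, 86, 1; 4.00: 15, 83, 1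
- cedar (time / h: homo dimer / %, product / %, substrate / %): 0.250: 7, 30, 58; 0.667: 12, 62, 29; 1.50: 12, 85, 3; 4.00: 11, 87, 0

(standard deviation of a reading: 1.5 percentage points)

- a species is counted by the substrate in it: one homo dimer counts as two
- the earlier runs were read with a standard deviation of 1.5 percentage points

- the flask that comes out highest in amount of homo dimer, in percent of the substrate charged, or "all alike" when all lie within 1.5 percentage points (dusk / midnight / dawn / spring / autumn / all alike)
- homo dimer at the end, in percent of the substrate charged, dusk
- homo dimer at the end, in percent of the substrate charged, midnight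
- homo dimer at the end, in percent of the substrate charged, dawn
- homo dimer at the end, in percent of the substrate charged, spring
- homo dimer at the end, in percent of the substrate charged, autumn

Oak's first row reads 1.10, and this reading, percent of product per percent of homo dimer near oak's charges, is the split, a selectivity factor. Larch's first row reads 0.650 on 8 mM of reagent, so the split is taken as rising in step with [reagent]. Its order in [substrate] can be had in two ways. Cedar's first row against oak's, on 10 mM against 20 mM, gives 1.96. Inside oak, the stretch from the first to the third row has a split of 2.06 at mean [substrate] 10.5 mM and mean [reagent] 10.3 mM, which gives 1.66.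

The two part, and the first way cheats: cedar's first row has already fallen to 58% of its substrate, lower than oak's 77%, yet both rows are booked at their charges. Within the scatter of such ratios, the order is taken as 1.50.

My own reckoning for the fed flasks takes [substrate] at 5.00 mM and [reagent] at 8.00 mM as a working guess. The split is then 4.40, and with 80.0% of the substrate reacted, homo dimer comes to 14.8% in midnight and in spring alike.

The forecast names dusk as highest and gives dusk 50%, midnight 19.5%, dawn 30%, spring 21% and autumn 32%, with the ground: “Spring comes out slightly higher than midnight because its portions give peaks of substrate”. My figure for spring stands lower than the forecast's.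

Spring gives 14.2% of homo dimer, midnight 15.4%, dawn 28.2% and autumn 30.4%, and dusk comes out highest at 52.3%, more than any of these.

    substrate + reagent → product, rate k1*[substrate]^0.5*[reagent] (k = 0.00280 M⁻⁰·⁵ s⁻¹)
    2 substrate → homo dimer (k = 0.00710 M⁻¹ s⁻¹)

At the end of spring, the path to product uses substrate 2.2 times as fast as the path to homo dimer. Spring's split at that moment, with 18.1% of the substrate charged and 15.4% of the reagent's own charge, reckons to 2.20. Dusk, with mean [substrate] 8.82 mM and mean [reagent] 4.78 mM over the first 2.0 h, reckons to a split of 1.12, an estimated share of 47.2% of reacted substrate in homo dimer, and dusk ends at 52.3%.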